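**Plan**

- Retrosynthetic cuts, in order: the aldehyde C=O of the 1-formylvinyl group (back to an isopropenyl CH3), both isovalerate C–O bonds, the C1'–H bond of the side-chain carbinol (back to the 5-acetyl ketone), the C3a–C3 bond of ring B, and the aryl C7a–O1 bond.
- Forward order: prenol → Sharpless epoxide → isopropenyl carbinol → SNAr ether with 4'-fluoro-3'-iodoacetophenone → α-aryloxy aldehyde → closure of ring B (C3a–C3) → ketone reduction → double acylation → allylic oxidation.
- Enabling feature: on ring A, O1 is para to the C5 acyl carbon and ortho to C3a. The acetyl group therefore activates fluoride displacement at C7a, yet is inert to an aryl–chromium bond at C3a. The O1–C2 tether holds the aldehyde carbon C3 within reach for a five-membered closure, and ring B (O1, C2, C3, C3a, C7a) is the only ring to be made.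
- Stereochemistry: C2 comes from the asymmetric epoxidation (L-(+)-tartrate) and is carried with retention; C3 is set by 1,2-induction from C2 in the ring closure (trans); C1' is set by catalyst-controlled transfer hydrogenation.

Key step: step 7

Assumption: 1-(4-fluoro-3-iodophenyl)ethan-1-one (5) is taken as a catalogue building block.

**Route**

Step 1
Reactants: 1 3-methylbut-2-en-1-ol (prenol)
Product: 2 [(2S)-3,3-dimethyloxiran-2-yl]methanol
Conditions: Ti(OiPr)4 (5 mol%), L-(+)-diethyl tartrate (6 mol%), tBuOOH (in isooctane), 4 Å molecular sieves, CH2Cl2, −20 °C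
Reagents that add atoms: tert-butyl hydroperoxide, CC(C)(C)OO
Why: Sharpless asymmetric epoxidation of a primary allylic alcohol, in which the catalyst formed from Ti(OiPr)4 and L-(+)-diethyl tartrate should deliver oxygen to the alkene face that gives the (S)-epoxide, whose CH carbon becomes C2 of the target.

Step 2
Reactants: 2 [(2S)-3,3-dimethyloxiran-2-yl]methanol
Product: 3 (3S)-3-{[(4-methoxybenzyl)oxy]methyl}-2,2-dimethyloxirane
Conditions: NaH, 4-methoxybenzyl chloride, nBu4NI (cat.), THF, 0 °C to rt
Reagents that add atoms: 4-methoxybenzyl chloride, COc1ccc(CCl)cc1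
Why: Williamson etherification of the primary alkoxide; a benzyl-type ether is chosen because it cannot migrate to the neighbouring oxygen under the basic conditions of step 4, as a silyl group would, and it leaves oxidatively in step 5.

Step 3
Reactants: 3 (3S)-3-{[(4-methoxybenzyl)oxy]methyl}-2,2-dimethyloxirane
Product: 4 (2R)-1-[(4-methoxybenzyl)oxy]-3-methylbut-3-en-2-ol
Conditions: Al(OiPr)3 (2 equiv), toluene, 110 °C
Reagents that add atoms: none
Why: Al(OiPr)3-promoted isomerization of a trisubstituted epoxide to an allylic alcohol, in which the tertiary C–O bond breaks as a methyl proton is removed while the secondary C–O bond stays intact, so the configuration is kept (the descriptor changes from S to R only through the priority order).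

Step 4
Reactants: 4 (2R)-1-[(4-methoxybenzyl)oxy]-3-methylbut-3-en-2-ol; 5 1-(4-fluoro-3-iodophenyl)ethan-1-one
Product: 6 1-[3-iodo-4-({(2R)-1-[(4-methoxybenzyl)oxy]-3-methylbut-3-en-2-yl}oxy)phenyl]ethan-1-one
Conditions: NaH, DMF, 0 °C; then 5, 0 °C to rt
Reagents that add atoms: none
Why: Nucleophilic aromatic substitution (addition–elimination) of the fluoride para to the acetyl group by the secondary alkoxide; the C–O bond at the stereocenter is not broken, so C2 keeps its configuration.

Step 5
Reactants: 6 1-[3-iodo-4-({(2R)-1-[(4-methoxybenzyl)oxy]-3-methylbut-3-en-2-yl}oxy)phenyl]ethan-1-one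
Product: 7 1-(4-{[(2R)-1-hydroxy-3-methylbut-3-en-2-yl]oxy}-3-iodophenyl)ethan-1-one
Conditions: DDQ, CH2Cl2/pH 7 phosphate buffer, 0 °C
Reagents that add atoms: none
Why: Oxidative cleavage of the 4-methoxybenzyl ether by hydride abstraction at its electron-rich benzylic position, which should leave the electron-poor aryl allyl ether, the alkene, the ketone and the iodide untouched.

Step 6
Reactants: 7 1-(4-{[(2R)-1-hydroxy-3-methylbut-3-en-2-yl]oxy}-3-iodophenyl)ethan-1-one
Product: 8 (2R)-2-(4-acetyl-2-iodophenoxy)-3-methylbut-3-enal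
Conditions: Dess–Martin periodinane, NaHCO3, CH2Cl2, 0 °C; filtered and used at once without chromatography
Reagents that add atoms: none
Why: Dess–Martin oxidation of the primary alcohol under buffered, base-free conditions, chosen so that the α-aryloxy β,γ-unsaturated aldehyde is formed and passed on without enolization at C2.

Step 7
Reactants: 8 (2R)-2-(4-acetyl-2-iodophenoxy)-3-methylbut-3-enal
Product: 10 1-[(2R,3S)-3-hydroxy-2-(prop-1-en-2-yl)-2,3-dihydro-1-benzofuran-5-yl]ethan-1-one, via arylchromium dichloride 9 (not isolated)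
Conditions: CrCl2 (5 equiv), NiCl2 (5 mol%), degassed DMF (0.01 M), rt
Reagents that add atoms: none
Why: Zerovalent nickel, formed from NiCl2 and CrCl2, inserts into the C–I bond and hands the aryl group to trivalent chromium to give 9, whose aryl–chromium bond then adds across the tethered aldehyde through a four-centre transition state, forming the C3a–C3 bond. The closest known reaction type is the Nozaki–Hiyama–Kishi coupling of an aryl iodide with an aldehyde, run here intramolecularly. Ring B closes in the 5-exo-trig mode. The new stereocenter C3 is controlled by C2 (substrate control): on the forming envelope the chromium-bound aldehyde oxygen should take the side away from the isopropenyl group to avoid eclipsing it, which gives the trans (3S) carbinol. The step needs addition to the aldehyde in preference to the methyl ketone, which the low reactivity of organochromium reagents toward ketones secures, and insertion into C–I in preference to ionization of the allylic aryl ether, which the iodide secures. It also needs C2 to keep its configuration, which the neutral, non-basic medium and the fast intramolecular capture should ensure.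

Step 8
Reactants: 10 1-[(2R,3S)-3-hydroxy-2-(prop-1-en-2-yl)-2,3-dihydro-1-benzofuran-5-yl]ethan-1-one
Product: 11 (2R,3S)-5-[(1R)-1-hydroxyethyl]-2-(prop-1-en-2-yl)-2,3-dihydro-1-benzofuran-3-ol
Conditions: RuCl[(R,R)-TsDPEN](p-cymene) (1 mol%), HCO2H/Et3N (5:2), EtOAc, rt
Reagents that add atoms: none
Why: Noyori asymmetric transfer hydrogenation of an aryl methyl ketone, in which the (R,R)-diamine ligand should deliver hydride through the six-membered outer-sphere transition state to the face that gives the (R)-carbinol at C1' under catalyst control, without touching the alkene or the C3 carbinol.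

Step 9
Reactants: 11 (2R,3S)-5-[(1R)-1-hydroxyethyl]-2-(prop-1-en-2-yl)-2,3-dihydro-1-benzofuran-3-ol; 12 3-methylbutanoic anhydride (isovaleric anhydride)
Product: 13 (1R)-1-[(2R,3S)-3-[(3-methylbutanoyl)oxy]-2-(prop-1-en-2-yl)-2,3-dihydro-1-benzofuran-5-yl]ethyl 3-methylbutanoate
Conditions: Et3N, DMAP (cat.), CH2Cl2, 0 °C to rt
Reagents that add atoms: none
Why: DMAP-catalysed acyl transfer esterifies both secondary benzylic alcohols in one operation without touching a stereocenter, and in the trans isomer the C2 hydrogen is syn to the C3 ester, so anti elimination to the benzofuran should be slow.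

Step 10
Reactants: 13 (1R)-1-[(2R,3S)-3-[(3-methylbutanoyl)oxy]-2-(prop-1-en-2-yl)-2,3-dihydro-1-benzofuran-5-yl]ethyl 3-methylbutanoate
Product: 15 (1R)-1-[(2R,3S)-3-[(3-methylbutanoyl)oxy]-2-(3-oxoprop-1-en-2-yl)-2,3-dihydro-1-benzofuran-5-yl]ethyl 3-methylbutanoate, via allylic alcohol 14 (not isolated)
Conditions: SeO2 (0.5 equiv), tBuOOH (3 equiv), CH2Cl2, rt; then the crude mixture with Dess–Martin periodinane, NaHCO3, CH2Cl2, 0 °C
Reagents that add atoms: tert-butyl hydroperoxide, CC(C)(C)OO (terminal oxidant); selenium dioxide, O=[Se]=O (oxygen carrier)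
Why: Selenium dioxide allylic oxidation (ene reaction, then 2,3-sigmatropic shift) should attack the methyl group of the 1,1-disubstituted alkene in preference to the oxygen-deactivated ring methine at C2, and the Dess–Martin oxidation converges the resulting alcohol and enal mixture on the enal without touching a stereocenter.

**Compound list**

1 | 3-methylbut-2-en-1-ol (prenol) | CC(C)=CCO | starting material
2 | [(2S)-3,3-dimethyloxiran-2-yl]methanol | CC1(C)O[C@H]1CO | intermediate
3 | (3S)-3-{[(4-methoxybenzyl)oxy]methyl}-2,2-dimethyloxirane | CC1(C)O[C@H]1COCc1ccc(OC)cc1 | intermediate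
4 | (2R)-1-[(4-methoxybenzyl)oxy]-3-methylbut-3-en-2-ol | O[C@H](C(C)=C)COCc1ccc(OC)cc1 | intermediate
5 | 1-(4-fluoro-3-iodophenyl)ethan-1-one | CC(=O)c1ccc(F)c(I)c1 | starting material
6 | 1-[3-iodo-4-({(2R)-1-[(4-methoxybenzyl)oxy]-3-methylbut-3-en-2-yl}oxy)phenyl]ethan-1-one | CC(=O)c1ccc(O[C@H](C(C)=C)COCc2ccc(OC)cc2)c(I)c1 | intermediate
7 | 1-(4-{[(2R)-1-hydroxy-3-methylbut-3-en-2-yl]oxy}-3-iodophenyl)ethan-1-one | CC(=O)c1ccc(O[C@H](C(C)=C)CO)c(I)c1 | intermediate
8 | (2R)-2-(4-acetyl-2-iodophenoxy)-3-methylbut-3-enal | CC(=O)c1ccc(O[C@H](C(C)=C)C=O)c(I)c1 | intermediate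
9 | {5-acetyl-2-[((2R)-3-methyl-1-oxobut-3-en-2-yl)oxy]phenyl}chromium dichloride (trivalent chromium) | CC(=O)c1ccc(O[C@H](C(C)=C)C=O)c([Cr](Cl)Cl)c1 | intermediate (not isolated)
10 | 1-[(2R,3S)-3-hydroxy-2-(prop-1-en-2-yl)-2,3-dihydro-1-benzofuran-5-yl]ethan-1-one | C=C(C)[C@H]1Oc2ccc(C(C)=O)cc2[C@@H]1O | intermediate
11 | (2R,3S)-5-[(1R)-1-hydroxyethyl]-2-(prop-1-en-2-yl)-2,3-dihydro-1-benzofuran-3-ol | C=C(C)[C@H]1Oc2ccc([C@@H](C)O)cc2[C@@H]1O | intermediate
12 | 3-methylbutanoic anhydride (isovaleric anhydride) | CC(C)CC(=O)OC(=O)CC(C)C | starting material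
13 | (1R)-1-[(2R,3S)-3-[(3-methylbutanoyl)oxy]-2-(prop-1-en-2-yl)-2,3-dihydro-1-benzofuran-5-yl]ethyl 3-methylbutanoate | C=C(C)[C@H]1Oc2ccc([C@@H](C)OC(=O)CC(C)C)cc2[C@@H]1OC(=O)CC(C)C | intermediate
14 | (1R)-1-[(2R,3S)-2-(3-hydroxyprop-1-en-2-yl)-3-[(3-methylbutanoyl)oxy]-2,3-dihydro-1-benzofuran-5-yl]ethyl 3-methylbutanoate | C=C(CO)[C@H]1Oc2ccc([C@@H](C)OC(=O)CC(C)C)cc2[C@@H]1OC(=O)CC(C)C | intermediate (not isolated)
15 | (1R)-1-[(2R,3S)-3-[(3-methylbutanoyl)oxy]-2-(3-oxoprop-1-en-2-yl)-2,3-dihydro-1-benzofuran-5-yl]ethyl 3-methylbutanoate | C=C(C=O)[C@H]1Oc2ccc([C@@H](C)OC(=O)CC(C)C)cc2[C@@H]1OC(=O)CC(C)C | target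

**Step count and risks**

Total step count: 10. Longest linear sequence: 10 steps (from 1 to 15).

Steps most likely to fail:

Step 7. The addition of the aryl–chromium bond to the aldehyde may show poor or reversed facial selectivity, so that the C3 epimer is the main product. The fallback sets out from 8 and corrects the configuration by an invertive esterification instead of relying on direct induction. The cyclization is run as before and the cis carbinol 1-[(2R,3R)-3-hydroxy-2-(prop-1-en-2-yl)-2,3-dihydro-1-benzofuran-5-yl]ethan-1-one F1 is collected. A Mitsunobu reaction with 3-methylbutanoic acid (PPh3, diisopropyl azodicarboxylate, THF, 0 °C) should install the isovalerate with inversion and give (2R,3S)-5-acetyl-2-(prop-1-en-2-yl)-2,3-dihydro-1-benzofuran-3-yl 3-methylbutanoate F2; the electron-withdrawing acetyl group para to O1 should hold back ionization at C3 at this stage. Transfer hydrogenation under the conditions of step 8 should then give (2R,3S)-5-[(1R)-1-hydroxyethyl]-2-(prop-1-en-2-yl)-2,3-dihydro-1-benzofuran-3-yl 3-methylbutanoate F3. Acylation of the remaining carbinol with 12 (Et3N, DMAP) brings the material back to the route at 13.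

Step 6. The β,γ double bond may migrate into conjugation with the aldehyde, and C2 may lose its configuration by enolization during oxidation and handling. The fallback sets out from 7 and carries the side chain as a tertiary alcohol, so that the aldehyde has no double bond to conjugate with. Mukaiyama hydration of the isopropenyl group (Co(acac)2 cat., PhSiH3, O2, THF/iPrOH, rt) should give 1-(4-{[(2S)-1,3-dihydroxy-3-methylbutan-2-yl]oxy}-3-iodophenyl)ethan-1-one F4. Dess–Martin oxidation of the primary alcohol should give (2R)-2-(4-acetyl-2-iodophenoxy)-3-hydroxy-3-methylbutanal F5. Ring closure with CrCl2 and NiCl2 as in step 7 should give 1-[(2S,3S)-3-hydroxy-2-(2-hydroxypropan-2-yl)-2,3-dihydro-1-benzofuran-5-yl]ethan-1-one F6. Transfer hydrogenation as in step 8 should give (2S,3S)-5-[(1R)-1-hydroxyethyl]-2-(2-hydroxypropan-2-yl)-2,3-dihydro-1-benzofuran-3-ol F7. Acylation with 12 should esterify only the two secondary alcohols and give (1R)-1-[(2S,3S)-2-(2-hydroxypropan-2-yl)-3-[(3-methylbutanoyl)oxy]-2,3-dihydro-1-benzofuran-5-yl]ethyl 3-methylbutanoate F8. Dehydration of the tertiary alcohol toward a methyl group (Burgess reagent, toluene, 50 °C) returns the material to the route at 13.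

Step 10. The allylic oxidation may be unselective, and the acidic selenium species may ionize the benzylic esters, with loss of isovaleric acid and aromatization to the benzofuran. The fallback sets out from 13 and replaces the selenium oxidation by a halogenation–oxidation pair. Ene-type chlorination with hypochlorous acid (Ca(OCl)2, solid CO2, CH2Cl2/H2O, 0 °C) should give (1R)-1-[(2R,3S)-2-(3-chloroprop-1-en-2-yl)-3-[(3-methylbutanoyl)oxy]-2,3-dihydro-1-benzofuran-5-yl]ethyl 3-methylbutanoate F9. Kornblum-type oxidation of the allylic chloride with N-methylmorpholine N-oxide (NaI cat., MeCN, rt) gives the enal and rejoins the route at 15.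

**Further compounds**

F1 | step 7 | 1-[(2R,3R)-3-hydroxy-2-(prop-1-en-2-yl)-2,3-dihydro-1-benzofuran-5-yl]ethan-1-one | C=C(C)[C@H]1Oc2ccc(C(C)=O)cc2[C@H]1O
F2 | step 7 | (2R,3S)-5-acetyl-2-(prop-1-en-2-yl)-2,3-dihydro-1-benzofuran-3-yl 3-methylbutanoate | C=C(C)[C@H]1Oc2ccc(C(C)=O)cc2[C@@H]1OC(=O)CC(C)C
F3 | step 7 | (2R,3S)-5-[(1R)-1-hydroxyethyl]-2-(prop-1-en-2-yl)-2,3-dihydro-1-benzofuran-3-yl 3-methylbutanoate | C=C(C)[C@H]1Oc2ccc([C@@H](C)O)cc2[C@@H]1OC(=O)CC(C)C
F4 | step 6 | 1-(4-{[(2S)-1,3-dihydroxy-3-methylbutan-2-yl]oxy}-3-iodophenyl)ethan-1-one | CC(=O)c1ccc(O[C@H](C(C)(C)O)CO)c(I)c1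
F5 | step 6 | (2R)-2-(4-acetyl-2-iodophenoxy)-3-hydroxy-3-methylbutanal | CC(=O)c1ccc(O[C@H](C(C)(C)O)C=O)c(I)c1
F6 | step 6 | 1-[(2S,3S)-3-hydroxy-2-(2-hydroxypropan-2-yl)-2,3-dihydro-1-benzofuran-5-yl]ethan-1-one | CC(C)(O)[C@H]1Oc2ccc(C(C)=O)cc2[C@@H]1O
F7 | step 6 | (2S,3S)-5-[(1R)-1-hydroxyethyl]-2-(2-hydroxypropan-2-yl)-2,3-dihydro-1-benzofuran-3-ol | CC(C)(O)[C@H]1Oc2ccc([C@@H](C)O)cc2[C@@H]1O
F8 | step 6 | (1R)-1-[(2S,3S)-2-(2-hydroxypropan-2-yl)-3-[(3-methylbutanoyl)oxy]-2,3-dihydro-1-benzofuran-5-yl]ethyl 3-methylbutanoate | CC(C)(O)[C@H]1Oc2ccc([C@@H](C)OC(=O)CC(C)C)cc2[C@@H]1OC(=O)CC(C)C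
F9 | step 10 | (1R)-1-[(2R,3S)-2-(3-chloroprop-1-en-2-yl)-3-[(3-methylbutanoyl)oxy]-2,3-dihydro-1-benzofuran-5-yl]ethyl 3-methylbutanoate | C=C(CCl)[C@H]1Oc2ccc([C@@H](C)OC(=O)CC(C)C)cc2[C@@H]1OC(=O)CC(C)C
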